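## Assumptions
- The target SMILES leaves the biaryl axes unspecified. I assume the natural (S)-configured axes, which the D-gluco chain should impose.
- The benzylic C1–OH is assumed to survive the final Pd(OH)2/H2 step.

## Retrosynthetic overview
1. The target comes from per-debenzylation (ten O-Bn) of the benzylated hydroxy-acid, which comes from selective opening of the C2–O lactone of the benzylated C-arylglucosidic polycycle.
2. The polycycle comes from a one-pot triple oxidative biaryl coupling (key step) of a C-arylglucosidic lactone carrying five mono-phenolic galloyl units. It forms the 4,6-HHDP ring, then the 2,3-biaryl (10-membered) ring, then the 3,5-bridging (11-membered) ring.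
3. That lactone comes from desilylation of the aldehydo-glucose penta-ester, then intramolecular Mg-phenoxide ortho-hydroxyalkylation of the aldehyde (C1–aryl bond, six-membered lactone).
4. The aldehydo penta-ester comes from D-glucose diethyl dithioacetal plus five units of 3,4-bis(benzyloxy)-5-(TBSO)benzoic acid, which comes from methyl gallate.
5. Ring-forming order: six-membered lactone, then the 11-membered 4,6-HHDP ring, then the 10-membered 2,3-biaryl ring, then the 11-membered 3,5-bridge.

## Route

**Step 1**
Reactants: 1 methyl gallate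
Product: 2 methyl 3,4-bis(benzyloxy)-5-hydroxybenzoate
Conditions: BnBr (2.0 equiv), KHCO3, DMF, rt
Reagents that add atoms: two molecules of benzyl bromide (two Bn groups incorporated): BrCc1ccccc1 ; BrCc1ccccc1
Why: Williamson etherification of the two most acidic phenols (4-OH, then 3-OH) under weakly basic conditions leaves the 5-OH free, which is the mono-phenol pattern needed for coupling; the 3,4- and 3,5-isomers and the tribenzyl ether are removed by chromatography.

**Step 2**
Reactants: 2 methyl 3,4-bis(benzyloxy)-5-hydroxybenzoate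
Product: 3 3,4-bis(benzyloxy)-5-hydroxybenzoic acid
Conditions: KOH, EtOH/H2O, reflux; then HCl to pH 2
Reagents that add atoms: water, O
Why: Saponification of the methyl ester (BnOH is not released because the benzyl ethers are stable), giving the free acid after acidification.

**Step 3**
Reactants: 3 3,4-bis(benzyloxy)-5-hydroxybenzoic acid
Product: 4 3,4-bis(benzyloxy)-5-(tert-butyldimethylsilyloxy)benzoic acid
Conditions: TBSCl (2.4 equiv), imidazole, DMF, rt; then THF/AcOH/H2O, rt, 30 min
Reagents that add atoms: tert-butyldimethylsilyl chloride (one TBS retained on the phenol): CC(C)(C)[Si](C)(C)Cl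
Why: Double silylation gives the silyl ether and the silyl ester, and mild aqueous acid cleaves only the labile silyl ester, so the phenol is masked during esterification.

**Step 4**
Reactants: 5 D-glucose
Product: 6 D-glucose diethyl dithioacetal
Conditions: EtSH, conc. HCl, 0 °C → rt
Reagents that add atoms: two molecules of ethanethiol (both EtS groups incorporated): CCS ; CCS
Why: Acid-catalysed dithioacetalisation locks the open-chain form and carries the D-gluco configuration at C2–C5 through unchanged.

**Step 5**
Reactants: 6 D-glucose diethyl dithioacetal (1 equiv); 4 3,4-bis(benzyloxy)-5-(TBSO)benzoic acid (five molecules incorporated, 6.5 equiv charged)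
Product: 7 penta-(3,4-bis(benzyloxy)-5-TBSO-benzoate) of 6
Conditions: EDC·HCl, DMAP, CH2Cl2, rt → 40 °C
Reagents that add atoms: four further molecules of acid 4 beyond the one listed as a reactant, so that five in total are incorporated: OC(=O)c1cc(O[Si](C)(C)C(C)(C)C)c(OCc2ccccc2)c(OCc2ccccc2)c1 ; OC(=O)c1cc(O[Si](C)(C)C(C)(C)C)c(OCc2ccccc2)c(OCc2ccccc2)c1 ; OC(=O)c1cc(O[Si](C)(C)C(C)(C)C)c(OCc2ccccc2)c(OCc2ccccc2)c1 ; OC(=O)c1cc(O[Si](C)(C)C(C)(C)C)c(OCc2ccccc2)c(OCc2ccccc2)c1
Why: Steglich per-acylation of all five sugar hydroxyls (five H2O formally lost, carried off as the urea) needs no sugar protection, and no carbinol stereocentre is touched.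

**Step 6**
Reactants: 7 penta-ester dithioacetal
Product: 8 aldehydo-D-glucose penta-ester
Conditions: HgCl2, CaCO3, MeCN/H2O 4:1, rt
Reagents that add atoms: water, O
Why: Hg(II)-promoted dethioacetalisation under buffered, non-enolising conditions gives the aldehyde without C2 epimerisation or β-acyloxy elimination (the same method gives aldehydo-glucose pentaacetate).

**Step 7**
Reactants: 8 aldehydo-D-glucose penta-ester
Product: 9 C-arylglucosidic δ-lactone with C1–OH (five free phenols)
Conditions: (i) TBAF/AcOH (6.5 equiv each), THF, 0 °C, 20 min; (ii) same pot, MgBr2·OEt2 (8 equiv), i-Pr2NEt (8 equiv), CH2Cl2, 0 °C → rt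
Reagents that add atoms: none
Why: Proposed new method: buffered desilylation gives five mono-phenols, and the Mg-phenoxide of the O2-galloyl adds through its free ortho carbon (C6) to the aldehyde via a chelated six-membered transition state. This forms the C1–aryl bond and closes the six-membered lactone (C1, C6, C1′, C=O, O2, C2). The new C1 stereocentre is set by substrate control from the adjacent C2 centre in the Mg-chelated half-chair, and the D-gluco chain fixes the facial bias. The closest known reaction is magnesium-phenoxide ortho-hydroxyalkylation (Casiraghi type), and the O2-ester tether makes this six-membered closure much more favourable than the 7–10-membered closures available to the other gallates.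

**Step 8 (key step)**
Reactants: 9 C-arylglucosidic lactone with five free phenols
Product: 10 benzylated lactone polycycle (three new biaryl bonds, five phenols, C1–OH)
Conditions: CuCl2 (12 equiv), n-BuNH2 (48 equiv), O2 (1 atm), CH2Cl2/MeOH 1:1 (≈2 mM), 4 Å MS, −10 °C → rt, 12 h
Reagents that add atoms: none (O2 is the terminal oxidant and only removes six H atoms as water)
Why: Proposed new method: the Cu(II)/amine system oxidises each mono-phenol to a phenoxyl/phenoxonium (cyclohexadienone-type) intermediate, so aromaticity is transiently broken. A neighbouring phenolate then attacks one ring carbon intramolecularly, and tautomerisation re-aromatises to the biaryl. Each galloyl ring has two equivalent ortho carbons, and the tether selects one, so the symmetry is broken. The lactone/glucose template assembles the rings in turn as 4,6-(S)-HHDP (11-membered), then the 2,3-biaryl (10-membered, through the O2 lactone), then the 3,5-biaryl (11-membered). The axes are set by central-to-axial transfer from the D-gluco chain. The closest known reactions are Cu-amine intramolecular oxidative coupling of 4,6-di-O-galloylglucose to (S)-HHDP and the biosynthetic casuarinin-to-vescalagin-type 3,5-coupling.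

**Step 9**
Reactants: 10 benzylated lactone polycycle
Product: 11 benzylated hydroxy-acid (free C2–OH and ring-C CO2H)
Conditions: LiOH·H2O (3 equiv), THF/H2O 5:1, 0 °C, 1 h; quench with aq. NaH2PO4 to pH 5
Reagents that add atoms: water, O
Why: Proposed new method: hydroxide opens the C2–O lactone by acyl–oxygen cleavage. The C2 alkoxide is a better leaving group than the others, being flanked by the C1–OH and the C3 acyloxy group, and the C1–OH can hydrogen-bond and deliver hydroxide. The other esters, which carry phenolate-bearing biaryl acyl groups, are deactivated towards hydroxide. The closest known reaction is hydroxyl-assisted saponification of β-hydroxy esters, and no stereocentre is touched.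

**Step 10**
Reactants: 11 benzylated hydroxy-acid
Product: 12 target
Conditions: H2 (1 atm), Pd(OH)2/C, THF/MeOH 1:1, rt, 24 h
Reagents that add atoms: none (H2 only adds hydrogen; toluene is lost)
Why: Hydrogenolysis removes all ten aryl benzyl ethers to give the fifteen aryl OH groups, and the sugar stereocentres and biaryl axes are unaffected.

## Compound list
1 | methyl gallate | COC(=O)c1cc(O)c(O)c(O)c1 | starting material
2 | methyl 3,4-bis(benzyloxy)-5-hydroxybenzoate | COC(=O)c1cc(O)c(OCc2ccccc2)c(OCc2ccccc2)c1 | intermediate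
3 | 3,4-bis(benzyloxy)-5-hydroxybenzoic acid | OC(=O)c1cc(O)c(OCc2ccccc2)c(OCc2ccccc2)c1 | intermediate
4 | 3,4-bis(benzyloxy)-5-(TBSO)benzoic acid | OC(=O)c1cc(O[Si](C)(C)C(C)(C)C)c(OCc2ccccc2)c(OCc2ccccc2)c1 | intermediate
5 | D-glucose (open-chain form) | O=C[C@H](O)[C@@H](O)[C@H](O)[C@H](O)CO | starting material
6 | D-glucose diethyl dithioacetal | CCSC(SCC)[C@H](O)[C@@H](O)[C@H](O)[C@H](O)CO | intermediate
7 | penta-ester of 6 with five units of 4 | CCSC(SCC)[C@H](OC(=O)c1cc(O[Si](C)(C)C(C)(C)C)c(OCc2ccccc2)c(OCc2ccccc2)c1)[C@@H](OC(=O)c1cc(O[Si](C)(C)C(C)(C)C)c(OCc2ccccc2)c(OCc2ccccc2)c1)[C@H](OC(=O)c1cc(O[Si](C)(C)C(C)(C)C)c(OCc2ccccc2)c(OCc2ccccc2)c1)[C@H](OC(=O)c1cc(O[Si](C)(C)C(C)(C)C)c(OCc2ccccc2)c(OCc2ccccc2)c1)COC(=O)c1cc(O[Si](C)(C)C(C)(C)C)c(OCc2ccccc2)c(OCc2ccccc2)c1 | intermediate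
8 | aldehydo-D-glucose penta-ester | O=C[C@H](OC(=O)c1cc(O[Si](C)(C)C(C)(C)C)c(OCc2ccccc2)c(OCc2ccccc2)c1)[C@@H](OC(=O)c1cc(O[Si](C)(C)C(C)(C)C)c(OCc2ccccc2)c(OCc2ccccc2)c1)[C@H](OC(=O)c1cc(O[Si](C)(C)C(C)(C)C)c(OCc2ccccc2)c(OCc2ccccc2)c1)[C@H](OC(=O)c1cc(O[Si](C)(C)C(C)(C)C)c(OCc2ccccc2)c(OCc2ccccc2)c1)COC(=O)c1cc(O[Si](C)(C)C(C)(C)C)c(OCc2ccccc2)c(OCc2ccccc2)c1 | intermediate
9 | C-arylglucosidic lactone, five free phenols | O[C@H]1c2c(O)c(OCc3ccccc3)c(OCc3ccccc3)cc2C(=O)O[C@@H]1[C@@H](OC(=O)c1cc(O)c(OCc3ccccc3)c(OCc3ccccc3)c1)[C@H](OC(=O)c1cc(O)c(OCc3ccccc3)c(OCc3ccccc3)c1)[C@H](OC(=O)c1cc(O)c(OCc3ccccc3)c(OCc3ccccc3)c1)COC(=O)c1cc(O)c(OCc3ccccc3)c(OCc3ccccc3)c1 | intermediate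
10 | benzylated lactone polycycle | O=C1OC[C@H]2OC(=O)c3cc(OCc7ccccc7)c(OCc7ccccc7)c(O)c3-c3c(OCc7ccccc7)c(OCc7ccccc7)c(O)c4c3C(=O)O[C@H]([C@@H](O6)[C@@H](O)c3c(O)c(OCc7ccccc7)c(OCc7ccccc7)c-4c3C6=O)[C@@H]2OC(=O)c2cc(OCc7ccccc7)c(OCc7ccccc7)c(O)c2-c2c1cc(OCc7ccccc7)c(OCc7ccccc7)c2O | intermediate
11 | benzylated hydroxy-acid | O=C1OC[C@H]2OC(=O)c3cc(OCc7ccccc7)c(OCc7ccccc7)c(O)c3-c3c(OCc7ccccc7)c(OCc7ccccc7)c(O)c4c3C(=O)O[C@H]([C@@H](O)[C@@H](O)c3c(O)c(OCc7ccccc7)c(OCc7ccccc7)c-4c3C(=O)O)[C@@H]2OC(=O)c2cc(OCc7ccccc7)c(OCc7ccccc7)c(O)c2-c2c1cc(OCc7ccccc7)c(OCc7ccccc7)c2O | intermediate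
12 | target | O=C1OC[C@H]2OC(=O)c3cc(O)c(O)c(O)c3-c3c(O)c(O)c(O)c4c3C(=O)O[C@H]([C@@H](O)[C@@H](O)c3c(O)c(O)c(O)c-4c3C(=O)O)[C@@H]2OC(=O)c2cc(O)c(O)c(O)c2-c2c1cc(O)c(O)c2O | target

## Totals
Total steps: 10. Longest linear sequence: 9 steps from methyl gallate (7 steps from D-glucose).

## Three steps most likely to fail
1. **Step 8 (triple oxidative coupling).** It may give wrong ring pairings (mixed ortho/para couplings), over-oxidation to quinones, or the wrong axial sense.
   - Fallback: change the bond-forming strategy. Use differentiated phenol protection (TES versus TBS) and bromogallates, form the 4,6-(S)-HHDP and the 2,3-biaryl by template-directed intramolecular Ullmann coupling, and close the 3,5-bridge last.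
2. **Step 7 (C-arylglucosidation).** It may give the wrong C1 epimer, acyl migration, or C2 epimerisation/β-elimination.
   - Fallback: follow the biosynthetic order. Install the 4,6-HHDP before unmasking the aldehyde, and run the hydroxyalkylation on the rigid HHDP-bearing aldehyde through its free ortho carbon.
3. **Step 9 (lactone opening).** It may be unselective against the other esters, or the product may re-lactonise.
   - Fallback: reverse the order of the last two steps and open the lactone enzymatically (tannase/esterase, pH 6 buffer) on the fully debenzylated polycycle instead of using chemical base.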